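## Retrosynthetic overview

1. The target comes from Z-selective semi-reduction of a C15≡C16 alkyne. That enyne comes from sila-Sonogashira coupling of a bicyclic enynol with 4-bromofuran-2(5H)-one, so the butenolide ring is bought intact, not built.
2. Rings A and B, both stereocentres (C5, C10) and the C8=C9 olefin come from one catalyst-controlled, proton-initiated head-to-tail bicyclization of an achiral acyclic C21 ester. Ring A closes first, ring B second in the same cascade, and a SiMe3 group on C9 ends it.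
3. The acyclic ester comes from a B-alkyl Suzuki coupling (C12–C13) of a 2-silyl tetraene with a (Z)-α-bromo enynoate, which fixes the 13E geometry.
4. The silyl tetraene comes from methyl-magnesiation and vinylation of a silyl enyne made from geranyl bromide and 1-(trimethylsilyl)propyne; the bromo enynoate comes from a Wittig reaction of 3-(trimethylsilyl)propynal.

Numbering used below is that of the final skeleton: C1–C10 for rings A and B, C11–C16 for the chain, C24 for the CH2OH carbon, C17–C19 and C25 for the butenolide.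

Catalyst A is the (S,S)-imidodiphosphorimidate acid HN[P(=NSO2C6F5)(O2Ar)]2, O2Ar = (S)-3,3′-bis(spiro[cyclopentane-1,9′-fluoren]-2′-yl)-1,1′-binaphthalene-2,2′-diolate. Assumption: this enantiomer (and the (R)-binaphthol acid of the first fallback) is the one that turns (3E,7E)-homofarnesol into (−)-ambrox, which has the ring A/B configuration of the target; if that control gives the antipode, the mirror-image catalyst is used.

## Route

Step 1
Reactants: 1 geranyl bromide; 2 trimethyl(prop-1-yn-1-yl)silane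
Product: 4 trimethyl[(5E)-6,10-dimethylundeca-5,9-dien-1-yn-1-yl]silane, via propargyllithium reagent 3 (not isolated)
Conditions: 2, n-BuLi, THF, −78 → −20 °C; then 1, −78 °C → rt
Reagents that add atoms: none
Why: Propargyl-anion alkylation (SN2 at the primary allylic bromide) makes the C6–C7 bond, keeps the E olefin of 1 and places silicon on the future C9.

Step 2
Reactants: 4 trimethyl[(5E)-6,10-dimethylundeca-5,9-dien-1-yn-1-yl]silane; 5 vinyl bromide
Product: 8 trimethyl[(3Z,7E)-4,8,12-trimethyltrideca-1,3,7,11-tetraen-3-yl]silane, via alkenylmagnesium bromide 6 (not isolated), via alkenylzinc bromide 7 (not isolated)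
Conditions: MeMgBr (3 equiv), Ni(acac)2 (10 mol %), AlMe3 (10 mol %), THF, rt; ZnBr2, 0 °C; then 5 (excess), Pd(PPh3)4 (5 mol %), 50 °C
Reagents that add atoms: methylmagnesium bromide, C[Mg]Br
Why: Nickel-catalysed syn-carbomagnesiation of the silylalkyne puts CH3 on the carbon remote from silicon (C8) and the metal on the silicon-bearing carbon (C9), and Mg-to-Zn exchange with Negishi coupling then adds C11–C12 with retention; any partial E/Z scrambling of this olefin is harmless because both of its carbons end as the sp2 carbons C8 and C9.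

Step 3
Reactants: 9 ethyl (triphenylphosphoranylidene)acetate; 10 3-(trimethylsilyl)prop-2-ynal
Product: 12 ethyl (2Z)-2-bromo-5-(trimethylsilyl)pent-2-en-4-ynoate, via bromo ylide 11 (not isolated)
Conditions: 9, NBS, CH2Cl2, −20 °C; then 10, → rt
Reagents that add atoms: N-bromosuccinimide, O=C1CCC(=O)N1Br
Why: One-pot ylide bromination and Wittig olefination; the ester-stabilised bromo ylide places the ester trans to the alkynyl group (2Z, minor 2E isomer removed by chromatography), the geometry that becomes 13E.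

Step 4
Reactants: 8 trimethyl[(3Z,7E)-4,8,12-trimethyltrideca-1,3,7,11-tetraen-3-yl]silane; 12 ethyl (2Z)-2-bromo-5-(trimethylsilyl)pent-2-en-4-ynoate
Product: 14 ethyl (2E)-2-[(3Z,7E)-4,8,12-trimethyl-3-(trimethylsilyl)trideca-3,7,11-trien-1-yl]-5-(trimethylsilyl)pent-2-en-4-ynoate, via alkyl-9-BBN borane 13 (not isolated)
Conditions: 8, 9-BBN, THF, 0 °C → rt; then 12, PdCl2(dppf) (5 mol %), AsPh3, aq. K3PO4, DMF, rt
Reagents that add atoms: none
Why: Anti-Markovnikov hydroboration of the only monosubstituted olefin, then B-alkyl Suzuki–Miyaura coupling at the C–Br bond with retention, so C12 ends cis to C15 and the ester trans to it.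

Step 5
Reactants: 14 ethyl (2E)-2-[(3Z,7E)-4,8,12-trimethyl-3-(trimethylsilyl)trideca-3,7,11-trien-1-yl]-5-(trimethylsilyl)pent-2-en-4-ynoate
Product: 16 ethyl (2E)-2-{2-[(4aS,8aS)-2,5,5,8a-tetramethyl-3,4,4a,5,6,7,8,8a-octahydronaphthalen-1-yl]ethyl}-5-(trimethylsilyl)pent-2-en-4-ynoate, via C8 carbocation 15 (not isolated)
Conditions: catalyst A (5 mol %), (CF3)3COH/CH2Cl2, −30 °C
Reagents that add atoms: none
Why: Proposed new method: a catalytic asymmetric, proton-initiated polyene bicyclization ended by a vinylsilane. The confined chiral acid protonates C3 of the terminal isopropylidene group on one face; the C5=C10 olefin (bond C4–C5) and then the silicon-bearing carbon C9 (bond C9–C10) add anti through a chair–chair (Stork–Eschenmoser) array, so C5 (α-H) and C10 (β-CH3) are set trans in one event under catalyst control. The tertiary, β-silyl-stabilised C8 cation 15 hands Me3Si+ to the fluoroalcohol, which places the new olefin only at C8=C9 and returns the proton to the catalyst; the electron-poor enynoate takes no part. Closest known reaction types: the imidodiphosphorimidate-catalysed asymmetric bicyclization of (3E,7E)-homofarnesol to (−)-ambrox in fluorinated alcohols, and vinylsilane-terminated cation–olefin cyclizations of the Fleming and Overman type.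

Step 6
Reactants: 16 ethyl (2E)-2-{2-[(4aS,8aS)-2,5,5,8a-tetramethyl-3,4,4a,5,6,7,8,8a-octahydronaphthalen-1-yl]ethyl}-5-(trimethylsilyl)pent-2-en-4-ynoate
Product: 17 (2E)-2-{2-[(4aS,8aS)-2,5,5,8a-tetramethyl-3,4,4a,5,6,7,8,8a-octahydronaphthalen-1-yl]ethyl}-5-(trimethylsilyl)pent-2-en-4-yn-1-ol
Conditions: i-Bu2AlH (2.5 equiv), CH2Cl2, −78 °C; aq. potassium sodium tartrate
Reagents that add atoms: none
Why: 1,2-Reduction of the conjugated ester by the aluminium hydride at low temperature leaves the alkynylsilane, the tetrasubstituted olefin and both stereocentres untouched.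

Step 7
Reactants: 17 (2E)-2-{2-[(4aS,8aS)-2,5,5,8a-tetramethyl-3,4,4a,5,6,7,8,8a-octahydronaphthalen-1-yl]ethyl}-5-(trimethylsilyl)pent-2-en-4-yn-1-ol; 18 4-bromofuran-2(5H)-one
Product: 19 4-[(3E)-4-(hydroxymethyl)-6-[(4aS,8aS)-2,5,5,8a-tetramethyl-3,4,4a,5,6,7,8,8a-octahydronaphthalen-1-yl]hex-3-en-1-yn-1-yl]furan-2(5H)-one
Conditions: 18, Pd(PPh3)4 (5 mol %), CuI (10 mol %), CsF, DMF, rt
Reagents that add atoms: none
Why: Sila-Sonogashira coupling: fluoride-triggered transfer of the alkynyl group from silicon to copper and palladium-catalysed coupling with the activated β-bromo butenolide form C16–C17 without a separate desilylation.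

Step 8
Reactants: 19 4-[(3E)-4-(hydroxymethyl)-6-[(4aS,8aS)-2,5,5,8a-tetramethyl-3,4,4a,5,6,7,8,8a-octahydronaphthalen-1-yl]hex-3-en-1-yn-1-yl]furan-2(5H)-one
Product: 20 4-[(1Z,3E)-4-(hydroxymethyl)-6-[(4aS,8aS)-2,5,5,8a-tetramethyl-3,4,4a,5,6,7,8,8a-octahydronaphthalen-1-yl]hexa-1,3-dien-1-yl]furan-2(5H)-one
Conditions: Zn dust activated with Cu(OAc)2 and AgNO3, MeOH/H2O (1:1), 40 °C
Reagents that add atoms: none
Why: Boland-type semi-reduction by activated zinc adds two hydrogens cis to the conjugated triple bond only, giving the 15Z olefin without touching the butenolide or the ring olefin.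

## Compound list

1 | geranyl bromide, (2E)-1-bromo-3,7-dimethylocta-2,6-diene | CC(C)=CCC/C(C)=C/CBr | starting material
2 | trimethyl(prop-1-yn-1-yl)silane | CC#C[Si](C)(C)C | starting material
3 | [3-(trimethylsilyl)prop-2-yn-1-yl]lithium | [Li]CC#C[Si](C)(C)C | intermediate
4 | trimethyl[(5E)-6,10-dimethylundeca-5,9-dien-1-yn-1-yl]silane | CC(C)=CCC/C(C)=C/CCC#C[Si](C)(C)C | intermediate
5 | vinyl bromide (bromoethene) | C=CBr | starting material
6 | bromo[(1Z,5E)-2,6,10-trimethyl-1-(trimethylsilyl)undeca-1,5,9-trien-1-yl]magnesium (CH3 and Mg cis) | CC(C)=CCC/C(C)=C/CC/C(C)=C(/[Mg]Br)[Si](C)(C)C | intermediate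
7 | bromo[(1E,5E)-2,6,10-trimethyl-1-(trimethylsilyl)undeca-1,5,9-trien-1-yl]zinc (CH3 and Zn cis) | CC(C)=CCC/C(C)=C/CC/C(C)=C(/[Zn]Br)[Si](C)(C)C | intermediate
8 | trimethyl[(3Z,7E)-4,8,12-trimethyltrideca-1,3,7,11-tetraen-3-yl]silane | C=C/C([Si](C)(C)C)=C(\C)CC/C=C(\C)CCC=C(C)C | intermediate
9 | ethyl (triphenylphosphoranylidene)acetate | CCOC(=O)C=P(c1ccccc1)(c1ccccc1)c1ccccc1 | starting material
10 | 3-(trimethylsilyl)prop-2-ynal | C[Si](C)(C)C#CC=O | starting material
11 | ethyl bromo(triphenylphosphoranylidene)acetate | CCOC(=O)C(Br)=P(c1ccccc1)(c1ccccc1)c1ccccc1 | intermediate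
12 | ethyl (2Z)-2-bromo-5-(trimethylsilyl)pent-2-en-4-ynoate | CCOC(=O)/C(Br)=C/C#C[Si](C)(C)C | intermediate
13 | 9-[(3Z,7E)-4,8,12-trimethyl-3-(trimethylsilyl)trideca-3,7,11-trien-1-yl]-9-borabicyclo[3.3.1]nonane | B1(CC/C([Si](C)(C)C)=C(\C)CC/C=C(\C)CCC=C(C)C)C2CCCC1CCC2 | intermediate
14 | ethyl (2E)-2-[(3Z,7E)-4,8,12-trimethyl-3-(trimethylsilyl)trideca-3,7,11-trien-1-yl]-5-(trimethylsilyl)pent-2-en-4-ynoate | CCOC(=O)/C(CC/C([Si](C)(C)C)=C(\C)CC/C=C(\C)CCC=C(C)C)=C/C#C[Si](C)(C)C | intermediate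
15 | bicyclic C8 carbocation: trans-decalin (5α-H, 10β-CH3) with cationic C8, SiMe3 axial (α) and the enynoate chain equatorial (β) on C9 | C[C+]1[C@@](CC/C(C(=O)OCC)=C\C#C[Si](C)(C)C)([Si](C)(C)C)[C@@]2(C)CCCC(C)(C)[C@@H]2CC1 | intermediate
16 | ethyl (2E)-2-{2-[(4aS,8aS)-2,5,5,8a-tetramethyl-3,4,4a,5,6,7,8,8a-octahydronaphthalen-1-yl]ethyl}-5-(trimethylsilyl)pent-2-en-4-ynoate | CC1=C(CC/C(C(=O)OCC)=C\C#C[Si](C)(C)C)[C@@]2(C)CCCC(C)(C)[C@@H]2CC1 | intermediate
17 | (2E)-2-{2-[(4aS,8aS)-2,5,5,8a-tetramethyl-3,4,4a,5,6,7,8,8a-octahydronaphthalen-1-yl]ethyl}-5-(trimethylsilyl)pent-2-en-4-yn-1-ol | CC1=C(CC/C(CO)=C\C#C[Si](C)(C)C)[C@@]2(C)CCCC(C)(C)[C@@H]2CC1 | intermediate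
18 | 4-bromofuran-2(5H)-one | O=C1OCC(Br)=C1 | starting material
19 | 4-[(3E)-4-(hydroxymethyl)-6-[(4aS,8aS)-2,5,5,8a-tetramethyl-3,4,4a,5,6,7,8,8a-octahydronaphthalen-1-yl]hex-3-en-1-yn-1-yl]furan-2(5H)-one | CC1=C(CC/C(CO)=C\C#CC3=CC(=O)OC3)[C@@]2(C)CCCC(C)(C)[C@@H]2CC1 | intermediate
20 | 4-[(1Z,3E)-4-(hydroxymethyl)-6-[(4aS,8aS)-2,5,5,8a-tetramethyl-3,4,4a,5,6,7,8,8a-octahydronaphthalen-1-yl]hexa-1,3-dien-1-yl]furan-2(5H)-one (CNP0232848.4) | CC1=C(CC/C(=C\C=C/C2=CC(=O)OC2)CO)[C@@]2(C)CCCC(C)(C)[C@@H]2CC1 | target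

## Step count and risk

Total steps: 8. Longest linear sequence: 7 (steps 1, 2, 4, 5, 6, 7, 8 from geranyl bromide); step 3 is a one-step branch.

The three steps most likely to fail:

**Step 5.** The vinylsilane may be protodesilylated before ring B closes. The cascade may stop at the monocycle, because the C9–C10 bond joins two fully substituted carbons. The enantiomer ratio may fall short on a substrate without a hydroxyl head group; it should be checked at 17 on a chiral phase. The fallback sets out from 14 and comes back at 16. Ring A alone is closed under reagent control with 2 equiv of the stoichiometric chiral acid (R)-2-[(2-fluorobenzyl)oxy]-2′-hydroxy-1,1′-binaphthyl·SnCl4 in toluene at −78 °C, a Lewis-acid-assisted Brønsted acid that works without an acidic fluoroalcohol medium. The monocyclic ester ethyl (2E)-2-[(3Z)-4-methyl-6-[(1S)-2,6,6-trimethylcyclohex-2-en-1-yl]-3-(trimethylsilyl)hex-3-en-1-yl]-5-(trimethylsilyl)pent-2-en-4-ynoate F2 is isolated; its exocyclic olefin isomer behaves alike, and any 16 formed directly is pooled. Ring B is then closed in a separate operation with SnCl4/CF3CO2H in CH2Cl2 at −78 °C under control of the C5 stereocentre, the vinylsilane again ending the reaction at C8=C9.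

**Step 2.** The hindered α-silyl alkenyl metal may couple poorly with vinyl bromide in the presence of excess MeMgBr. The fallback sets out from 4 and comes back at 8. The carbomagnesiation is run as before, but the alkenylmagnesium bromide 6 is quenched with I2 to give the isolable iodide [(1E,5E)-1-iodo-2,6,10-trimethylundeca-1,5,9-trien-1-yl]trimethylsilane F1. After purification, F1 is joined to tributyl(vinyl)stannane in a separate Stille coupling (Pd(PPh3)4, CuI, DMF, 60 °C).

**Step 8.** Over-reduction or loss of Z purity is possible on a triple bond conjugated to both an enol-type diene and the butenolide. The fallback sets out from 17 and comes back at 20 without passing through 19. The alkynylsilane is cleaved (K2CO3, MeOH) to the terminal enynol (2E)-2-{2-[(4aS,8aS)-2,5,5,8a-tetramethyl-3,4,4a,5,6,7,8,8a-octahydronaphthalen-1-yl]ethyl}pent-2-en-4-yn-1-ol F3. Rhodium-catalysed trans-hydroboration with pinacolborane ([Rh(cod)Cl]2, P(i-Pr)3, Et3N) gives the (Z)-alkenylboronate (2E,4Z)-2-{2-[(4aS,8aS)-2,5,5,8a-tetramethyl-3,4,4a,5,6,7,8,8a-octahydronaphthalen-1-yl]ethyl}-5-(4,4,5,5-tetramethyl-1,3,2-dioxaborolan-2-yl)penta-2,4-dien-1-ol F4. Suzuki–Miyaura coupling of F4 with 18 (Pd(PPh3)4, K3PO4, THF/H2O, rt) forms C16–C17 with the Z olefin already in place.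

## Further compounds

F1 | step 2 | [(1E,5E)-1-iodo-2,6,10-trimethylundeca-1,5,9-trien-1-yl]trimethylsilane | CC(C)=CCC/C(C)=C/CC/C(C)=C(/I)[Si](C)(C)C
F2 | step 5 | ethyl (2E)-2-[(3Z)-4-methyl-6-[(1S)-2,6,6-trimethylcyclohex-2-en-1-yl]-3-(trimethylsilyl)hex-3-en-1-yl]-5-(trimethylsilyl)pent-2-en-4-ynoate | CC1=CCCC(C)(C)[C@@H]1CC/C(C)=C(/CC/C(C(=O)OCC)=C\C#C[Si](C)(C)C)[Si](C)(C)C
F3 | step 8 | (2E)-2-{2-[(4aS,8aS)-2,5,5,8a-tetramethyl-3,4,4a,5,6,7,8,8a-octahydronaphthalen-1-yl]ethyl}pent-2-en-4-yn-1-ol | CC1=C(CC/C(CO)=C\C#C)[C@@]2(C)CCCC(C)(C)[C@@H]2CC1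
F4 | step 8 | (2E,4Z)-2-{2-[(4aS,8aS)-2,5,5,8a-tetramethyl-3,4,4a,5,6,7,8,8a-octahydronaphthalen-1-yl]ethyl}-5-(4,4,5,5-tetramethyl-1,3,2-dioxaborolan-2-yl)penta-2,4-dien-1-ol | CC1=C(CC/C(CO)=C\C=C/B3OC(C)(C)C(C)(C)O3)[C@@]2(C)CCCC(C)(C)[C@@H]2CC1
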